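## Structural features

The target is a dibenzylbutyrolactone lignan. It has one γ-butyrolactone ring (O1, C2=O, C3, C4, C5) with a 4-hydroxy-3-methoxybenzyl group on C3 and a 3,4,5-trimethoxybenzyl group on C4, each joined through a CH2 link. C3 and C4 are the only stereocentres; they are adjacent, both are R, and the two benzyl groups are trans on the ring. The C3–C4 bond is the 8–8′ bond of the lignan skeleton and joins two C6–C3 halves of nearly equal size at the centre of the molecule. Because the two aryl groups differ, there is no hidden symmetry, and the carbonyl must end up on the guaiacyl side, which rules out symmetric succinate or diol intermediates. C3 is α to the carbonyl and can be equilibrated to the more stable trans arrangement. C4 is configurationally fixed, bears no heteroatom and has three sterically similar carbon substituents, so it carries the absolute configuration and is the hard centre to set. Fragile groups are the free phenol (acidic, easily oxidised), the two electron-rich arenes, the base-sensitive lactone and the epimerisable C3–H. The key step exploits the chain C2(=O)–C3–C4–C5 of the lactone ring: with C5 read as an alkene carbon, this chain is a γ,δ-unsaturated acid, the retron of a [3,3]-sigmatropic rearrangement of an allylic ester whose new σ bond is exactly C3–C4.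

## Logic of the disconnections

**18 ⇒ 17.** The phenolic O–H is written back as an O–CH2Ph bond. A free phenol would quench the strong base of the key step, would be silylated, and would make its ring the most ozone-sensitive site. The skeleton is not simplified, but every earlier step becomes chemoselective. The forward release must be neutral so that the lactone and C3 are untouched. Hydrogenolysis meets this demand because no other benzylic carbon–heteroatom bond is present.

**17 ⇒ 14 (through 16 and 15).** The ring bonds O1–C2 and C5–O1 are cut, and C5 is redrawn as the inner carbon of an (E)-propenyl group. This uncovers the γ,δ-unsaturated acid retron. The ring disappears, and the side on which the carbonyl sits is fixed by construction, since C2 is a carboxyl carbon and C5 an alkene carbon. The forward alkene cleavage must spare three alkoxyarene rings and must not leave C4 for long as the α-carbon of an aldehyde. C3 can be equilibrated at this stage.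

**14 ⇒ 10 (through 13, 12 and 11), the key disconnection.**
- The central C3–C4 bond is cut, and with it both stereocentres are removed at once.
- In their place stand one ester C–O bond and one carbinol stereocentre that can be bought.
- In one sentence: a [3,3]-sigmatropic shift of the silyl ketene acetal of the chiral allylic ester 10 makes the C3–C4 bond and both stereocentres in one event. This sentence does not fit the enolate benzylation most chemists would draw first, in which C3–C4 is already present.
- The gain is the largest of the route: a congested C–C bond between two different halves becomes an acylation.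
- The forward step demands a geometrically pure E alkene, an enantiopure carbinol, faithful suprafacial chirality transfer, and a defined ketene acetal geometry. The last of these can be corrected later.

**10 ⇒ 3 + 9.** The acyl–oxygen bond of the ester is cut. This splits the molecule into its two C6–C3 halves, each reached in one or two steps. The forward step must activate the acid and never the alcohol, so that the carbinol C–O bond and its configuration are kept.

**9 ⇒ 7.** The E alkene is written back as an alkyne. Each alkene geometry maps onto the opposite C4 configuration in the key step, so the geometry must come from a stereospecific reaction and not from an equilibrium. A hydroxyl-directed trans reduction is required, without migration of the unsaturation towards the arene.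

**7 ⇒ 4 + 5.** The C(sp)–CH2 bond next to the trimethoxyphenyl ring is cut. This leads to a commercial enantiopure alkynol and a commercial benzylic halide. C-benzylation must win over O-benzylation, and no strong base may remain to isomerise the skipped aryl-alkyne.

**3 ⇒ 1.** The O–CH2Ph bond is cut, which leads to a commercial phenolic acid. The phenol must be alkylated while the carboxyl group ends up free.

## Other disconnections considered

**Alternative 1:** (the first that comes to mind)
- Cut: the C3–CH2 bond of the guaiacyl side.
- Forward key step: the lithium enolate of (R)-4-(3,4,5-trimethoxybenzyl)dihydrofuran-2(3H)-one A1 is alkylated with 4-(benzyloxy)-3-methoxybenzyl bromide A2, anti to the C4 substituent, to give 17.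
- Ground for preferring the chosen plan: this step solves only the easy centre, because C3 falls into the trans arrangement under thermodynamic control anyway. The hard centre C4 and the C3–C4 bond are pushed back into A1, which needs an asymmetric synthesis of its own of several steps. A2 is a labile, electron-rich benzylic bromide that must also be made. The stereocentres are set one after the other, and the overall count is higher than in the chosen plan.

**Alternative 2:**
- Cut: the same C3–C4 bond, but as a carbene C–H insertion that also closes the ring.
- Forward key step: a chiral dirhodium(II) catalyst converts the diazo ester 3-(3,4,5-trimethoxyphenyl)propyl 3-[4-(benzyloxy)-3-methoxyphenyl]-2-diazopropanoate A3 into 17.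
- Ground for preferring the chosen plan: the carbene from A3 carries β-hydrogens, and their 1,2-shift to an alkene is intramolecular and normally faster than insertion into an unactivated methylene. The neighbouring benzylic CH2 competes through six-ring closure. Enantiocontrol of this reaction type rests on unsubstituted diazoacetates. Leaving out the α-benzyl group leads back to A1 and hence to Alternative 1.

**Alternative 3:**
- Cut: no C–C bond. The C3–H and C4–H bonds are cut, so that both stereocentres come as a group from the flat butenolide 3-[4-(benzyloxy)-3-methoxybenzyl]-4-(3,4,5-trimethoxybenzyl)furan-2(5H)-one A4.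
- Forward key step: enantioselective reduction (ene-reductase, copper hydride or hydrogenation), then equilibration at C3 to give 17.
- Ground for preferring the chosen plan: this route is shorter on paper, but the key step is not defensible.
  - The alkene is tetrasubstituted, and hydride must reach a fully substituted C4 whose two faces differ only through the distant O1 and C2=O.
  - The known catalysts of these classes are established for less substituted enoates.
  - The four benzylic, γ-acidic hydrogens of A4 invite migration of the double bond into conjugation with an arene.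
  - The plan therefore fails the second test.

Key step: step 5

Remark on the chemistry: the SMILES is read as the trans-(3R,4R) lactone. Ring atoms are numbered O1, C2 (C=O), C3, C4, C5. Ar = 4-(benzyloxy)-3-methoxyphenyl and Ar′ = 3,4,5-trimethoxyphenyl. Compounds 1, 4 and 5 are taken to be commercial.

## Steps

Step 1
Reactants: 1 3-(4-hydroxy-3-methoxyphenyl)propanoic acid (dihydroferulic acid)
Product: 3 3-[4-(benzyloxy)-3-methoxyphenyl]propanoic acid, via benzyl ester 2 (not isolated)
Conditions: BnBr (2.3 equiv), K2CO3 (2.5 equiv), DMF, 60 °C; then NaOH, MeOH/H2O, 50 °C; then 2 M HCl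
Reagents that add atoms: benzyl bromide, BrCc1ccccc1; sodium hydroxide, [Na+].[OH-]
Why: Williamson alkylation of phenoxide and carboxylate, followed by saponification of the benzyl ester at its acyl–oxygen bond; the aryl benzyl ether is inert to hydroxide, and no stereocentre is involved.

Step 2
Reactants: 4 (R)-but-3-yn-2-ol; 5 3,4,5-trimethoxybenzyl bromide
Product: 7 (2R)-5-(3,4,5-trimethoxyphenyl)pent-3-yn-2-ol, via bis(bromomagnesium) alkynide alkoxide 6 (not isolated)
Conditions: 4 (1.1 equiv), EtMgBr (2.1 equiv), THF, 0 °C → rt; CuBr·SMe2 (10 mol %), then 5 (1.0 equiv), 50 °C; aq. NH4Cl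
Reagents that add atoms: ethylmagnesium bromide, CC[Mg]Br (supplies the MgBr groups of 6 only; none of its atoms remain in 7)
Why: Copper-catalysed coupling of an alkynyl Grignard reagent with a benzylic bromide; the magnesium alkoxide is a poor nucleophile, so C-benzylation should prevail, and all EtMgBr is consumed before 5 is added, so nothing basic enough remains to isomerise the skipped aryl-alkyne. The carbinol centre is not touched and stays R.

Step 3
Reactants: 7 (2R)-5-(3,4,5-trimethoxyphenyl)pent-3-yn-2-ol
Product: 9 (2R,3E)-5-(3,4,5-trimethoxyphenyl)pent-3-en-2-ol, via cyclic sodium alkenylalanate 8 (not isolated)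
Conditions: Red-Al (1.6 equiv), THF, 0 °C → rt; aq. Rochelle salt
Reagents that add atoms: Red-Al, sodium bis(2-methoxyethoxy)aluminium dihydride, [Na+].COCCO[AlH2-]OCCOC (supplies the aluminate unit of 8 only; only hydrogen remains in 9)
Why: Hydroxyl-directed trans-hydroalumination of a propargylic alcohol: the alkoxide-bound aluminium hydride delivers H to C3 and Al to C4 within the five-membered ring of 8, and protonolysis with retention should give the E alkene only. The carbinol centre and the aryl methyl ethers are not affected.

Step 4
Reactants: 3 3-[4-(benzyloxy)-3-methoxyphenyl]propanoic acid; 9 (2R,3E)-5-(3,4,5-trimethoxyphenyl)pent-3-en-2-ol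
Product: 10 (2R,3E)-5-(3,4,5-trimethoxyphenyl)pent-3-en-2-yl 3-[4-(benzyloxy)-3-methoxyphenyl]propanoate
Conditions: DCC (1.1 equiv), DMAP (10 mol %), CH2Cl2, 0 °C → rt
Reagents that add atoms: none
Why: Steglich esterification: only the acid is activated (O-acylisourea, acylpyridinium) and the C–O bond of the allylic alcohol is never broken, so the R configuration and the E alkene are kept.

Step 5
Reactants: 10 (2R,3E)-5-(3,4,5-trimethoxyphenyl)pent-3-en-2-yl 3-[4-(benzyloxy)-3-methoxyphenyl]propanoate
Product: 14 (2R,3S,4E)-2-[4-(benzyloxy)-3-methoxybenzyl]-3-(3,4,5-trimethoxybenzyl)hex-4-enoic acid, via lithium Z(O)-enolate 11 (not isolated), via (Z)-silyl ketene acetal 12 (not isolated), via TBS ester 13 (not isolated)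
Conditions: LDA (1.2 equiv), THF/DMPU (3:1), −78 °C; TBSCl (1.3 equiv), −78 °C → rt, then 50 °C; 1 M HCl, THF, rt
Reagents that add atoms: lithium diisopropylamide, [Li+].CC(C)[N-]C(C)C (lithium of 11 only); tert-butyldimethylsilyl chloride, CC(C)(C)[Si](C)(C)Cl (silyl group of 12 and 13 only; no atom of either reagent remains in 14)
Why: Ireland–Claisen rearrangement with 1,3-chirality transfer, a known reaction type for allylic esters of simple alkanoic acids. LDA in the presence of the dipolar cosolvent deprotonates 10 through an open transition state to the Z(O)-enolate 11 (CH2Ar cis to OLi), O-silylation freezes this geometry in 12, and on warming 12 undergoes a concerted, suprafacial [3,3] shift in which the carbinol C–O bond breaks while the C3–C4 bond forms; dilute acid then cleaves the silyl ester 13. No ring is closed in the product: the only ring is the six-membered chair transition state, which leaves C2, C3, C4 and C5 of the future lactone in one chain at the right oxidation levels. C4 is controlled by the (R)-carbinol centre together with the E alkene, because the carbinol methyl group takes the pseudo-equatorial site (a pseudo-axial methyl would meet the silyloxy-bearing carbon in a 1,3-diaxial contact), so that C3 attacks the alkene face from which the oxygen leaves, which maps the R carbinol onto the C4 configuration of 18 and gives an E propenyl group. C3 is controlled by the ketene acetal geometry: in the chair of 12 both CH2Ar and CH2Ar′ are pseudo-equatorial, which corresponds to the syn acid (2R,3S) and hence to the trans-(3R,4R) lactone. The step needs ester α-deprotonation rather than attack on the allylic–benzylic CH2 (secured by the much higher acidity of the ester α-H under kinetic conditions at −78 °C), O- rather than C-silylation (favoured by TBSCl in DMPU) and chair over boat (the norm for acyclic E-allylic esters). Leakage through the other ketene acetal geometry or through a boat turns over only the enolate face, that is C3 and never C4, and C3 is equilibrated in step 6, so the step is forgiving exactly where it is least certain.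

Step 6
Reactants: 14 (2R,3S,4E)-2-[4-(benzyloxy)-3-methoxybenzyl]-3-(3,4,5-trimethoxybenzyl)hex-4-enoic acid
Product: 17 (3R,4R)-3-[4-(benzyloxy)-3-methoxybenzyl]-4-(3,4,5-trimethoxybenzyl)dihydrofuran-2(3H)-one, via secondary ozonide 15 (not isolated), via hydroxy acid 16 (not isolated)
Conditions: O3, CH2Cl2, −78 °C (Sudan Red 7B as end-point indicator); NaBH4, MeOH, −78 → 0 °C; 2 M HCl, rt; crude lactone: DBU (0.2 equiv), CH2Cl2, rt
Reagents that add atoms: ozone, [O-][O+]=O
Why: Ozonolysis with borohydride work-up, acid-catalysed γ-lactonisation and base equilibration of the α-centre, all standard operations. The isolated 1,2-dialkyl alkene reacts with ozone much faster than the alkoxyarenes when the gas is metered against an indicator dye, and hydride takes the peroxidic product straight to the primary alcohol 16, so C4 is hardly exposed as the α-carbon of an aldehyde. Under DBU only C3 can epimerise and it settles in the more stable trans arrangement, so C3 = R follows from C4 = R whatever the diastereomeric purity of 14.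

Step 7
Reactants: 17 (3R,4R)-3-[4-(benzyloxy)-3-methoxybenzyl]-4-(3,4,5-trimethoxybenzyl)dihydrofuran-2(3H)-one
Product: 18 (3R,4R)-3-(4-hydroxy-3-methoxybenzyl)-4-(3,4,5-trimethoxybenzyl)dihydrofuran-2(3H)-one (target)
Conditions: H2 (1 atm), 10% Pd/C, EtOAc/EtOH, rt
Reagents that add atoms: none
Why: Hydrogenolysis of an aryl benzyl ether under neutral conditions; the lactone, the methyl ethers and both stereocentres are not affected, and the other benzylic carbons bear no heteroatom and are not cleaved.

## Compound list

1 | 3-(4-hydroxy-3-methoxyphenyl)propanoic acid (dihydroferulic acid) | OC(=O)CCc1ccc(O)c(OC)c1 | starting material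
2 | benzyl 3-[4-(benzyloxy)-3-methoxyphenyl]propanoate | O=C(CCc1ccc(OCc2ccccc2)c(OC)c1)OCc1ccccc1 | intermediate
3 | 3-[4-(benzyloxy)-3-methoxyphenyl]propanoic acid | OC(=O)CCc1ccc(OCc2ccccc2)c(OC)c1 | intermediate
4 | (R)-but-3-yn-2-ol | C[C@@H](O)C#C | starting material
5 | 3,4,5-trimethoxybenzyl bromide | BrCc1cc(OC)c(OC)c(OC)c1 | starting material
6 | bis(bromomagnesium) alkynide alkoxide of (R)-but-3-yn-2-ol | C[C@@H](O[Mg]Br)C#C[Mg]Br | intermediate
7 | (2R)-5-(3,4,5-trimethoxyphenyl)pent-3-yn-2-ol | C[C@@H](O)C#CCc1cc(OC)c(OC)c(OC)c1 | intermediate
8 | sodium (5R)-2,2-bis(2-methoxyethoxy)-5-methyl-3-(3,4,5-trimethoxybenzyl)-2,5-dihydro-1,2-oxaaluminol-2-uide (cyclic alkenylalanate) | [Na+].C[C@H]1O[Al-](OCCOC)(OCCOC)C(Cc2cc(OC)c(OC)c(OC)c2)=C1 | intermediate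
9 | (2R,3E)-5-(3,4,5-trimethoxyphenyl)pent-3-en-2-ol | C[C@@H](O)/C=C/Cc1cc(OC)c(OC)c(OC)c1 | intermediate
10 | (2R,3E)-5-(3,4,5-trimethoxyphenyl)pent-3-en-2-yl 3-[4-(benzyloxy)-3-methoxyphenyl]propanoate | C[C@@H](OC(=O)CCc1ccc(OCc2ccccc2)c(OC)c1)/C=C/Cc1cc(OC)c(OC)c(OC)c1 | intermediate
11 | lithium Z(O)-enolate of 10 (CH2Ar cis to OLi) | [Li+].C[C@@H](O/C([O-])=C/Cc1ccc(OCc2ccccc2)c(OC)c1)/C=C/Cc1cc(OC)c(OC)c(OC)c1 | intermediate
12 | (Z)-tert-butyldimethylsilyl ketene acetal of 10 (CH2Ar cis to OSi) | C[C@@H](O/C(O[Si](C)(C)C(C)(C)C)=C/Cc1ccc(OCc2ccccc2)c(OC)c1)/C=C/Cc1cc(OC)c(OC)c(OC)c1 | intermediate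
13 | tert-butyldimethylsilyl (2R,3S,4E)-2-[4-(benzyloxy)-3-methoxybenzyl]-3-(3,4,5-trimethoxybenzyl)hex-4-enoate | CC(C)(C)[Si](C)(C)OC(=O)[C@H](Cc1ccc(OCc2ccccc2)c(OC)c1)[C@@H](Cc1cc(OC)c(OC)c(OC)c1)/C=C/C | intermediate
14 | (2R,3S,4E)-2-[4-(benzyloxy)-3-methoxybenzyl]-3-(3,4,5-trimethoxybenzyl)hex-4-enoic acid | OC(=O)[C@H](Cc1ccc(OCc2ccccc2)c(OC)c1)[C@@H](Cc1cc(OC)c(OC)c(OC)c1)/C=C/C | intermediate
15 | (2R,3R)-2-[4-(benzyloxy)-3-methoxybenzyl]-3-(5-methyl-1,2,4-trioxolan-3-yl)-4-(3,4,5-trimethoxyphenyl)butanoic acid (trioxolane centres undefined) | OC(=O)[C@H](Cc1ccc(OCc2ccccc2)c(OC)c1)[C@@H](Cc1cc(OC)c(OC)c(OC)c1)C1OOC(C)O1 | intermediate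
16 | (2R,3R)-2-[4-(benzyloxy)-3-methoxybenzyl]-4-hydroxy-3-(3,4,5-trimethoxybenzyl)butanoic acid | OC(=O)[C@H](Cc1ccc(OCc2ccccc2)c(OC)c1)[C@@H](Cc1cc(OC)c(OC)c(OC)c1)CO | intermediate
17 | (3R,4R)-3-[4-(benzyloxy)-3-methoxybenzyl]-4-(3,4,5-trimethoxybenzyl)dihydrofuran-2(3H)-one | COc1cc(C[C@H]2C(=O)OC[C@@H]2Cc2cc(OC)c(OC)c(OC)c2)ccc1OCc1ccccc1 | intermediate
18 | (3R,4R)-3-(4-hydroxy-3-methoxybenzyl)-4-(3,4,5-trimethoxybenzyl)dihydrofuran-2(3H)-one | COc1cc(C[C@H]2C(=O)OC[C@@H]2Cc2cc(OC)c(OC)c(OC)c2)ccc1O | target

## Step count and least certain steps

Total step count: 7. Longest linear sequence: 6 steps (2 → 3 → 4 → 5 → 6 → 7, from 4 and 5). Step 1 is a one-step side branch.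

**Step 5 (key step).**
The most likely failure is incomplete 1,3-chirality transfer, that is, partial passage through the chair in which the carbinol methyl group is pseudo-axial. With an E alkene the only penalty for that chair is the 1,3-diaxial contact with the silyloxy-bearing carbon. Because the propenyl group is cut off in step 6, such leakage would reappear as a loss of enantiomeric purity at C4 that no equilibration can repair. A second concern is slow silylation, with fragmentation of the ester enolate into ketene and alkoxide.

The fallback changes the stereochemical pairing of the two π-systems. It sets out from 5 and 3 and comes back to the route at 13.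
- (S)-But-3-yn-2-ol F1 is benzylated with 5 by the chemistry of step 2 to give (2S)-5-(3,4,5-trimethoxyphenyl)pent-3-yn-2-ol F2.
- Semihydrogenation over Lindlar catalyst gives (2S,3Z)-5-(3,4,5-trimethoxyphenyl)pent-3-en-2-ol F3.
- Steglich esterification with 3 gives (2S,3Z)-5-(3,4,5-trimethoxyphenyl)pent-3-en-2-yl 3-[4-(benzyloxy)-3-methoxyphenyl]propanoate F4.
- Enolisation with LDA in THF without cosolvent (closed transition state, CH2Ar trans to OLi) and silylation give the (E)-silyl ketene acetal F5.
- In the chair of F5 both benzylic substituents are pseudo-axial and anti to each other. A pseudo-axial methyl group would now collide with the cis CH2Ar′ group, so the transfer should be stricter.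
- Both the carbinol configuration and the alkene geometry are inverted, and the ketene acetal geometry is inverted as well. The same silyl ester 13 results.

**Step 2.**
The most likely failures are Wurtz-type homocoupling of the electron-rich benzylic bromide, competing O-benzylation of the magnesium alkoxide, and propargyl–allene isomerisation of the skipped aryl-alkyne under basic conditions.

The fallback reverses the order of alkene and C–C bond formation. It sets out from 4 and 5 and comes back at 9, bypassing 7 and step 3.
- Zirconium-catalysed syn-hydroboration of 4 with pinacolborane gives, after aqueous release of the alcohol, (2R,3E)-4-(4,4,5,5-tetramethyl-1,3,2-dioxaborolan-2-yl)but-3-en-2-ol F6.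
- F6 is joined to 5 by a Suzuki–Miyaura sp2–sp3 coupling (Pd(dppf)Cl2, K2CO3, THF/H2O) with retention of the E geometry.

**Step 3.**
The most likely failures are migration of the unsaturation into conjugation with the arene and incomplete hydroalumination. Both arise because the benzylic–propargylic CH2 is acidic towards the basic aluminate.

The fallback is a neutral, two-stage trans reduction. It sets out from 7 and comes back at 9.
- Ruthenium-catalysed trans-hydrosilylation ([Cp*Ru(MeCN)3]PF6, (EtO)3SiH, CH2Cl2) gives (2R,3Z)-4-(triethoxysilyl)-5-(3,4,5-trimethoxyphenyl)pent-3-en-2-ol F7.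
- Protodesilylation with CuI/TBAF, with retention, gives the E alkene.

**Step 6.**
The most likely failures are over-oxidation of the alkoxyarene rings or of the benzyl ether by excess ozone, and epimerisation at C4 at the aldehyde oxidation level before hydride arrives.

The fallback avoids ozone and masks the acid. It sets out from 14 and comes back at 17.
- Methylation (MeI, K2CO3, DMF) gives methyl (2R,3S,4E)-2-[4-(benzyloxy)-3-methoxybenzyl]-3-(3,4,5-trimethoxybenzyl)hex-4-enoate F8.
- Lemieux–Johnson cleavage (cat. OsO4, NaIO4, 2,6-lutidine, dioxane/H2O) gives methyl (2R,3R)-2-[4-(benzyloxy)-3-methoxybenzyl]-3-formyl-4-(3,4,5-trimethoxyphenyl)butanoate F9.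
- NaBH4 in MeOH at 0 °C reduces the aldehyde, and the resulting alkoxide closes onto the ester to give 17. The DBU equilibration follows as in step 6.

## Further compounds

F1 | step 5 | (S)-but-3-yn-2-ol | C[C@H](O)C#C
F2 | step 5 | (2S)-5-(3,4,5-trimethoxyphenyl)pent-3-yn-2-ol | C[C@H](O)C#CCc1cc(OC)c(OC)c(OC)c1
F3 | step 5 | (2S,3Z)-5-(3,4,5-trimethoxyphenyl)pent-3-en-2-ol | C[C@H](O)/C=C\Cc1cc(OC)c(OC)c(OC)c1
F4 | step 5 | (2S,3Z)-5-(3,4,5-trimethoxyphenyl)pent-3-en-2-yl 3-[4-(benzyloxy)-3-methoxyphenyl]propanoate | C[C@H](OC(=O)CCc1ccc(OCc2ccccc2)c(OC)c1)/C=C\Cc1cc(OC)c(OC)c(OC)c1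
F5 | step 5 | (E)-tert-butyldimethylsilyl ketene acetal of F4 (CH2Ar trans to OSi) | C[C@H](O/C(O[Si](C)(C)C(C)(C)C)=C\Cc1ccc(OCc2ccccc2)c(OC)c1)/C=C\Cc1cc(OC)c(OC)c(OC)c1
F6 | step 2 | (2R,3E)-4-(4,4,5,5-tetramethyl-1,3,2-dioxaborolan-2-yl)but-3-en-2-ol | C[C@@H](O)/C=C/B1OC(C)(C)C(C)(C)O1
F7 | step 3 | (2R,3Z)-4-(triethoxysilyl)-5-(3,4,5-trimethoxyphenyl)pent-3-en-2-ol | C[C@@H](O)/C=C(/Cc1cc(OC)c(OC)c(OC)c1)[Si](OCC)(OCC)OCC
F8 | step 6 | methyl (2R,3S,4E)-2-[4-(benzyloxy)-3-methoxybenzyl]-3-(3,4,5-trimethoxybenzyl)hex-4-enoate | COC(=O)[C@H](Cc1ccc(OCc2ccccc2)c(OC)c1)[C@@H](Cc1cc(OC)c(OC)c(OC)c1)/C=C/C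
F9 | step 6 | methyl (2R,3R)-2-[4-(benzyloxy)-3-methoxybenzyl]-3-formyl-4-(3,4,5-trimethoxyphenyl)butanoate | COC(=O)[C@H](Cc1ccc(OCc2ccccc2)c(OC)c1)[C@@H](Cc1cc(OC)c(OC)c(OC)c1)C=O
A1 | alternative 1 | (R)-4-(3,4,5-trimethoxybenzyl)dihydrofuran-2(3H)-one | O=C1C[C@@H](Cc2cc(OC)c(OC)c(OC)c2)CO1
A2 | alternative 1 | 4-(benzyloxy)-3-methoxybenzyl bromide | BrCc1ccc(OCc2ccccc2)c(OC)c1
A3 | alternative 2 | 3-(3,4,5-trimethoxyphenyl)propyl 3-[4-(benzyloxy)-3-methoxyphenyl]-2-diazopropanoate | [N-]=[N+]=C(Cc1ccc(OCc2ccccc2)c(OC)c1)C(=O)OCCCc1cc(OC)c(OC)c(OC)c1
A4 | alternative 3 | 3-[4-(benzyloxy)-3-methoxybenzyl]-4-(3,4,5-trimethoxybenzyl)furan-2(5H)-one | O=C1OCC(Cc2cc(OC)c(OC)c(OC)c2)=C1Cc1ccc(OCc2ccccc2)c(OC)c1
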